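The synthesis rests on making the hydroquinone (ring A, C17–C22; carbons numbered C1–C22 in SMILES order, heteroatoms not counted) last. Ring A shares its C17–C22 edge with a five-membered ring whose other atoms, C16, C6 and C11, already belong to the cyclohexene (ring C). Two ethynylboronate arms held cis-1,3-diaxial on C16 and C11 therefore need only acetylene to close both rings in one metal-catalysed [2+2+2] cycloaddition, with boron placed on C18 and C21, the future phenol carbons. The precursor is a trans-fused, prenylated decalin enedione carrying both alkynylboronates anti to the prenyl group; it comes from a quinone-monoketal Diels–Alder reaction and two enolate quaternisations. Ene-type closure of C4–C8 and boron-to-oxygen exchange finish the route.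

Key step: step 7

Remarks on the chemistry (each one line):
- Rings: A = hydroquinone C17–C22; B = dione ring C6–C11; C = cyclohexene C6, C11, C12, C13, C15, C16; C1–C5 are the prenyl carbons, C14 the methyl group of ring C.
- Numbered compounds are building blocks and intermediates; "Reagents that add atoms" names the other reagents that leave atoms in a product.
- Assumption: (S)-BINOL is taken to give the enantiomer of 7 that is drawn; if the antipode forms, (R)-BINOL is used and nothing else changes.
- A 2-prenylbenzoquinone would take up the diene at its unsubstituted double bond, so the dienophile is the monoketal 6 and the prenyl group is placed on C6 afterwards.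
- Boron is exchanged for oxygen only after C4–C8 is closed, and with an amine N-oxide, because a peroxide would epoxidise the enedione and could oxidise the hydroquinone further.
- In the target the isopropenyl group on C4 is exo (toward the C7 bridge, trans to C9); a concerted ene reaction would give the C4 epimer, so C4–C8 is closed under Lewis-acid, stepwise conditions.

Step 1
Reactants: 1 ethynyltrimethylsilane; 2 (E)-1,2-dichloroethene
Product: 3 (E)-(4-chlorobut-3-en-1-yn-1-yl)trimethylsilane
Conditions: Pd(PPh3)4 (2 mol %), CuI (5 mol %), n-BuNH2, Et2O, rt; 2 in fivefold excess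
Reagents that add atoms: none
Why: Sonogashira coupling of a terminal alkyne with an alkenyl chloride; the excess of 2 limits the reaction to one carbon–chlorine bond and the E geometry is retained.

Step 2
Reactants: 3 (E)-(4-chlorobut-3-en-1-yn-1-yl)trimethylsilane; 4 isopropenylmagnesium bromide
Product: 5 (E)-trimethyl(5-methylhexa-3,5-dien-1-yn-1-yl)silane
Conditions: Pd(PPh3)4 (3 mol %), THF, 0 °C to rt
Reagents that add atoms: none
Why: Kumada–Corriu coupling of the alkyne-activated alkenyl chloride with an alkenyl Grignard reagent proceeds with retention of the E geometry and leaves the silylalkyne untouched.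

Step 3
Reactants: 5 (E)-trimethyl(5-methylhexa-3,5-dien-1-yn-1-yl)silane; 6 1,4-dioxaspiro[4.5]deca-6,9-dien-8-one
Product: 7 all-cis adduct 7-methyl-5-[(trimethylsilyl)ethynyl]-4a,5,8,8a-tetrahydro-4H-spiro[naphthalene-1,2'-[1,3]dioxolan]-4-one (H6 H11 H16 on one face; C7 ketone; C10 dioxolane)
Conditions: (S)-BINOL (20 mol %), TiCl2(Oi-Pr)2 (20 mol %), 4 Å molecular sieves, CH2Cl2, −30 °C to rt
Reagents that add atoms: none
Why: Enantioselective Lewis-acid-catalysed Diels–Alder reaction of a quinone monoketal: the titanium–BINOL complex binds the only carbonyl group of 6, the unsubstituted diene terminus C12 bonds to the β-carbon (C11) and the alkyne-bearing terminus C16 to the α-carbon (C6), endo approach puts H6, H11 and H16 on one face, and the chiral ligand selects the enone face and with it the absolute configuration at C16, the one centre of the three that is carried unchanged to the target.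

Step 4
Reactants: 7 all-cis adduct; 8 1-bromo-3-methylbut-2-ene (prenyl bromide)
Product: 10 7-methyl-4a-(3-methylbut-2-en-1-yl)-5-[(trimethylsilyl)ethynyl]-4a,5,8,8a-tetrahydronaphthalene-1,4-dione (prenyl on C6 trans to the C16 alkyne), via C6-prenylated dioxolane ketal 9 (not isolated)
Conditions: LDA, THF, −78 °C; 8, DMPU, −78 to 0 °C; then 2 M HCl, rt
Reagents that add atoms: water, O
Why: Alkylation of a kinetic ketone enolate and acetal hydrolysis in one flask: C6–H is the only acidic hydrogen of 7, allylic strain with the enolate oxygen turns the alkyne on C16 axial so that prenyl bromide enters C6 from the opposite face (new quaternary centre with prenyl trans to the alkyne), and aqueous acid then frees the C10 ketone, the configuration at C11 being irrelevant because C11 becomes trigonal in step 5.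

Step 5
Reactants: 10 prenylated silylalkynyl enedione; 11 1-[(trimethylsilyl)ethynyl]-1,2-benziodoxol-3(1H)-one
Product: 13 5,8a-diethynyl-7-methyl-4a-(3-methylbut-2-en-1-yl)-4a,5,8,8a-tetrahydronaphthalene-1,4-dione (both alkynes on one face of ring C; prenyl on the other; trans ring fusion), via C11-ethynyl C18-silyl diyne 12 (not isolated)
Conditions: KHMDS, THF, −78 °C; 11, Bu4NF, −78 °C; then Bu4NF, 0 °C
Reagents that add atoms: none
Why: Electrophilic α-alkynylation of a ketone enolate with an ethynylbenziodoxolone released from 11 by fluoride (conjugate addition to the iodine-bound alkyne, loss of 2-iodobenzoate, 1,2-hydrogen shift): C11–H is the only enolisable position of 10, the flat ring B keeps C7 in the enolate plane so that the prenyl CH2 on C6 stands axial and screens one face, the ethynyl group therefore enters anti to prenyl and on the side of the slim axial alkyne of C16, which sets C11 and the trans ring fusion, and the second portion of fluoride removes the silyl group from the other alkyne.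

Step 6
Reactants: 13 trans-fused diyne
Product: 14 7-methyl-4a-(3-methylbut-2-en-1-yl)-5,8a-bis[(4,4,5,5-tetramethyl-1,3,2-dioxaborolan-2-yl)ethynyl]-4a,5,8,8a-tetrahydronaphthalene-1,4-dione (configuration as in 13)
Conditions: i-PrOBpin (3 equiv), IPrAgCl (5 mol %), Cs2CO3 (20 mol %), MeCN, rt
Reagents that add atoms: 2-isopropoxy-4,4,5,5-tetramethyl-1,3,2-dioxaborolane, CC(C)OB1OC(C)(C)C(C)(C)O1
Why: Silver-catalysed C–H borylation of terminal alkynes, in which a silver acetylide hands its alkynyl group to the alkoxyboronate: both ketones lack α-hydrogens and are flanked by quaternary carbons, so they tolerate the catalytic carbonate, and no stereocentre is involved.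

Step 7
Reactants: 14 bis(alkynylboronate) enedione; 15 acetylene
Product: 16 bis-borylated benzo-bridged enedione (ring A with Bpin on C18 and C21 fused through C17–C22 to the five-membered ring C16–C6–C11; prenyl on C6; ring B enedione)
Conditions: Cp*RuCl(cod) (10 mol %), acetylene (1 atm), ClCH2CH2Cl, rt; 14 added over 6 h
Reagents that add atoms: none
Why: Proposed new method: on the Cp*RuCl fragment the two alkynylboronate arms should couple oxidatively to a ruthenacyclopentadiene (new C17–C22 bond), acetylene should then insert, and reductive elimination should form C18–C19 and C20–C21 and release the catalyst. The closest known reaction type is the ruthenium- or cobalt-catalysed [2+2+2] cycloaddition of 1,6-diynes with a monoalkyne, alkynylboronates included, which gives fused arylboronates; new here are a diyne whose tether is a 1,3-diaxially substituted ring, so that the carbocycle formed is bridged, and boron on both diyne termini. The five-membered ring (C6, C11, C22, C17, C16) closes in the oxidative coupling, as the carbocyclic part of the metallacycle, and ring A closes in the insertion and reductive elimination sequence. No stereocentre is created; C6, C11 and C16 are untouched, and it is their configuration (both arms axial on the same face of the locked trans-fused ring C, anti to prenyl) that brings C17 and C22 within bonding distance. The step needs chemoselectivity, that is one diyne plus one acetylene in preference to diyne oligomerisation, acetylene trimerisation or uptake of the enedione and the trisubstituted alkenes, and this should be secured by the chelating 1,6-diyne, slow addition of 14 under an acetylene atmosphere and a catalyst that works at room temperature. Regiochemistry is fixed by the tether: the boron-bearing termini can only become C18 and C21.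

Step 8
Reactants: 16 bis-borylated benzo-bridged enedione
Product: 17 bis-borylated bridged diketone (16 with the C4–C8 bond closed; isopropenyl exo on C4; C9 now CH2; Bpin on C18 and C21)
Conditions: Me2AlCl (1.5 equiv), CH2Cl2, −78 to −20 °C
Reagents that add atoms: none
Why: Lewis-acid-induced intramolecular ene cyclisation of an activated 1,6-diene, which runs stepwise (conjugate addition of the alkene, then loss of a methyl proton) and for such substrates gives the trans-disposed cyclopentane where the concerted thermal reaction gives cis: aluminium on the C10 carbonyl makes C8 electrophilic, C4 can reach C8 only on the face of ring B that bears C5 (this fixes C8), closure of the five-membered ring is preferred to attack at C9, which would demand a boat-shaped ring B, and the extended transition state places the CMe2 unit toward the C7 bridge and away from the C9–C10–C11 bridge, which sets C4 with the isopropenyl group exo.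

Step 9
Reactants: 17 bis-borylated bridged diketone
Product: 18 CNP0287617.1 (target hydroquinone; OH on C18 and C21)
Conditions: Me3NO·2H2O (3 equiv), THF, rt to 50 °C, argon; aq. NH4Cl work-up
Reagents that add atoms: trimethylamine N-oxide, C[N+](C)(C)[O-]
Why: Oxidation of arylboronates with an amine N-oxide (oxygen binds to boron, the aryl group shifts from boron to oxygen, the borate ester is hydrolysed on work-up): the reagent attacks neither the ketones nor the alkenes and is too weak an oxidant to take the hydroquinone on to the quinone, and no stereocentre is involved.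

Compound list
1 | ethynyltrimethylsilane | C#C[Si](C)(C)C | starting material
2 | (E)-1,2-dichloroethene | Cl/C=C/Cl | starting material
3 | (E)-(4-chlorobut-3-en-1-yn-1-yl)trimethylsilane | Cl/C=C/C#C[Si](C)(C)C | intermediate
4 | isopropenylmagnesium bromide | C=C(C)[Mg]Br | starting material
5 | (E)-trimethyl(5-methylhexa-3,5-dien-1-yn-1-yl)silane | C=C(C)/C=C/C#C[Si](C)(C)C | intermediate
6 | 1,4-dioxaspiro[4.5]deca-6,9-dien-8-one | O=C1C=CC2(C=C1)OCCO2 | starting material
7 | all-cis adduct 7-methyl-5-[(trimethylsilyl)ethynyl]-4a,5,8,8a-tetrahydro-4H-spiro[naphthalene-1,2'-[1,3]dioxolan]-4-one | [C@@H]23C(=O)C=CC4(OCCO4)[C@@H]2CC(C)=C[C@@H]3C#C[Si](C)(C)C | intermediate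
8 | 1-bromo-3-methylbut-2-ene (prenyl bromide) | CC(C)=CCBr | starting material
9 | C6-prenylated dioxolane ketal (prenyl trans to the alkyne; cis ring fusion) | CC(C)=CC[C@@]23C(=O)C=CC4(OCCO4)[C@@H]2CC(C)=C[C@@H]3C#C[Si](C)(C)C | intermediate (not isolated)
10 | 7-methyl-4a-(3-methylbut-2-en-1-yl)-5-[(trimethylsilyl)ethynyl]-4a,5,8,8a-tetrahydronaphthalene-1,4-dione (either C11 epimer serves) | CC(C)=CC[C@@]23C(=O)C=CC(=O)[C@@H]2CC(C)=C[C@@H]3C#C[Si](C)(C)C | intermediate
11 | 1-[(trimethylsilyl)ethynyl]-1,2-benziodoxol-3(1H)-one | C[Si](C)(C)C#CI1OC(=O)c2ccccc12 | starting material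
12 | C11-ethynyl C18-silyl diyne | CC(C)=CC[C@@]23C(=O)C=CC(=O)[C@@]2(C#C)CC(C)=C[C@@H]3C#C[Si](C)(C)C | intermediate (not isolated)
13 | 5,8a-diethynyl-7-methyl-4a-(3-methylbut-2-en-1-yl)-4a,5,8,8a-tetrahydronaphthalene-1,4-dione (alkynes cis, prenyl trans to both, trans ring fusion) | CC(C)=CC[C@@]23C(=O)C=CC(=O)[C@@]2(C#C)CC(C)=C[C@@H]3C#C | intermediate
14 | 5,8a-bis(pinacolborylethynyl) analogue of 13 (key-step precursor) | CC(C)=CC[C@@]23C(=O)C=CC(=O)[C@@]2(C#CB4OC(C)(C)C(C)(C)O4)CC(C)=C[C@@H]3C#CB4OC(C)(C)C(C)(C)O4 | intermediate
15 | acetylene | C#C | starting material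
16 | bis-borylated benzo-bridged enedione (key-step product) | CC(C)=CC[C@@]23C(=O)C=CC(=O)[C@@]21CC(C)=C[C@@H]3c2c(B4OC(C)(C)C(C)(C)O4)ccc(B4OC(C)(C)C(C)(C)O4)c21 | intermediate
17 | bis-borylated bridged diketone (C4–C8 closed, isopropenyl exo) | C=C(C)[C@H]1C[C@@]23C(=O)[C@@H]1CC(=O)[C@@]21CC(C)=C[C@@H]3c2c(B4OC(C)(C)C(C)(C)O4)ccc(B4OC(C)(C)C(C)(C)O4)c21 | intermediate
18 | CNP0287617.1 | C=C(C)[C@H]1C[C@@]23C(=O)[C@@H]1CC(=O)[C@@]21CC(C)=C[C@@H]3c2c(O)ccc(O)c21 | target

Total step count: 9. Longest linear sequence: 9 steps (from 1 and 2 to 18; 6 enters at step 3).

Steps most likely to fail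

Step 7 (the step that carries the new method). The strained cis-1,3-diaxial diyne may fail to couple on the metal, so that 14 oligomerises or acetylene is consumed as benzene, or the alkynyl carbon–boron bonds may be lost by protodeborylation. The fallback uses known chemistry only: ring A is carried in ready-made on the diene and the five-membered ring is closed by palladium-catalysed intramolecular α-arylation of the C10 ketone, which can only give the cis-bridged ring. It sets out from 6. The Diels–Alder reaction of step 3 with (E)-2-bromo-1,4-dimethoxy-3-(3-methylbuta-1,3-dien-1-yl)benzene F1 (Horner–Wadsworth–Emmons reaction of 2-bromo-3,6-dimethoxybenzaldehyde with diethyl (2-methylallyl)phosphonate) should give the all-cis aryl adduct F2. Prenylation as in step 4 gives the aryl prenyl ketal F3 and, after acid, the aryl prenyl enedione F4. Pd(OAc)2, P(t-Bu)3 and K3PO4 in toluene at 80 °C then join C11 to C22 and give the dimethoxy benzo-bridged enedione F5. Me2AlCl as in step 8 gives the dimethoxy diketone F6, (NH4)2Ce(NO3)6 in aqueous MeCN gives the quinone diketone F7, and Na2S2O4 reduces it to 18, where the detour rejoins the route.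

Step 5. The enolate may be attacked on the face that carries the prenyl group (wrong C11 epimer, no ring closure possible later), or carbon–carbon bond formation next to the quaternary C6 may fail with the bulky iodane. In the fallback the ethynyl group is built from a one-carbon electrophile. It sets out from 10. KHMDS and gaseous formaldehyde in THF at −78 °C give the hydroxymethyl ketone F8, the smallest possible electrophile entering anti to the axial prenyl CH2. Dess–Martin periodinane gives the keto aldehyde F9. Dimethyl (1-diazo-2-oxopropyl)phosphonate with K2CO3 in MeOH (Seyferth–Gilbert homologation) turns the formyl group into the ethynyl group and strips the silyl group from the second alkyne, which returns the material to 13. If the facial preference itself proves to be syn to prenyl, the tethered closure given for step 7 applies, since it never forms the C11–C22 bond intermolecularly.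

Step 8. Ring closure may follow the concerted ene course, in which the hydrogen is handed directly to C9 and the isopropenyl group is forced endo (C4 epimer), or the alkene may attack C9 and close a six-membered ring. The fallback is a halide-terminated polar cyclisation followed by elimination. It sets out from 16. TiCl4 in CH2Cl2 at −78 °C should give the tertiary chloride F10, the C2 cation being trapped by chloride from the extended transition state before any hydrogen can be transferred. DBU in toluene at 80 °C then removes HCl toward a methyl group (six accessible hydrogens against one hindered methine) and gives 17.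

Further compounds
F1 | step 7 | (E)-2-bromo-1,4-dimethoxy-3-(3-methylbuta-1,3-dien-1-yl)benzene | C=C(C)/C=C/c1c(Br)c(OC)ccc1OC
F2 | step 7 | all-cis aryl adduct (analogue of 7 with 2-bromo-3,6-dimethoxyphenyl on C16) | [C@@H]23C(=O)C=CC4(OCCO4)[C@@H]2CC(C)=C[C@@H]3c2c(Br)c(OC)ccc2OC
F3 | step 7 | aryl prenyl ketal (prenyl on C6 trans to the aryl group) | CC(C)=CC[C@@]23C(=O)C=CC4(OCCO4)[C@@H]2CC(C)=C[C@@H]3c2c(Br)c(OC)ccc2OC
F4 | step 7 | aryl prenyl enedione | CC(C)=CC[C@@]23C(=O)C=CC(=O)[C@@H]2CC(C)=C[C@@H]3c2c(Br)c(OC)ccc2OC
F5 | step 7 | dimethoxy benzo-bridged enedione (analogue of 16 with OMe on C18 and C21) | CC(C)=CC[C@@]23C(=O)C=CC(=O)[C@@]21CC(C)=C[C@@H]3c2c(OC)ccc(OC)c21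
F6 | step 7 | dimethoxy diketone (dimethyl ether of 18) | C=C(C)[C@H]1C[C@@]23C(=O)[C@@H]1CC(=O)[C@@]21CC(C)=C[C@@H]3c2c(OC)ccc(OC)c21
F7 | step 7 | quinone diketone (quinone of 18) | C=C(C)[C@H]1C[C@@]23C(=O)[C@@H]1CC(=O)[C@@]21CC(C)=C[C@@H]3C2=C1C(=O)C=CC2=O
F8 | step 5 | hydroxymethyl ketone (CH2OH on C11, anti to prenyl) | CC(C)=CC[C@@]23C(=O)C=CC(=O)[C@@]2(CO)CC(C)=C[C@@H]3C#C[Si](C)(C)C
F9 | step 5 | keto aldehyde (CHO on C11) | CC(C)=CC[C@@]23C(=O)C=CC(=O)[C@@]2(C=O)CC(C)=C[C@@H]3C#C[Si](C)(C)C
F10 | step 8 | tertiary chloride (2-chloropropan-2-yl on C4, exo) | CC(C)(Cl)[C@H]1C[C@@]23C(=O)[C@@H]1CC(=O)[C@@]21CC(C)=C[C@@H]3c2c(B4OC(C)(C)C(C)(C)O4)ccc(B4OC(C)(C)C(C)(C)O4)c21
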